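Take the constants one at a time and ask how far the outcome hangs on each.

    J + Q → X + E (k1 = 18.6 /M/min)
    E + Q → X + L (k2 = 15.2 /M/min)
    L + Q → X + Z (k3 = 8.65 /M/min)
    D ⇌ X, rate k4*(cs4 - [X]) while solid is left; crystals form when [X] > cs4 (cs4 = 2.4 mM, k4 = 2.18 /min)

J 10 mM (in portions, 4); Q 9.50 mM; time 12 h; the portions of J follow each other after 4.0 min, the first at the start

- what is said of X includes D
- D is a solid; its amount is given per volume of the solution
- the reaction counts as stopped when no species that holds the J changes by six tenths of a point or more over the second half of the time
- run time (flask): 12 h

- why nothing more happens at 12 h, or that something still does (Q has run out first / it is still moving / all of J has reacted)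
- how much of the J has reacted by 12 h
- how much E there is at 12 h, in percent of the J charged
- how much L there is at 12 h, in percent of the J charged
- how much Z there is at 12 h, in percent of the J charged

The solubility and the dissolution coefficient can be passed over: X stands on the right of the first three steps, and no rate there contains it, so neither its saturation nor its loss into crystals touches J.

The sizes of the three rate constants need no great care for telling whether the run is over by its end. The half-lives of J, E and L by their own steps, with the other concentrations as charged, 0.065 h, 0.080 h and 0.14 h, are short against the 12 h of the run . Beside them stand their ratios, 0.817 and 0.465 against the first step, and the gap of 4.0 min between portions, which is about the half-life of J. You need these to share the exchanges among E, L and Z, but not to count them.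

The charges must be known well. Each step takes one Q and makes one exchange, so once Q is used up, E + 2 L + 3 Z, in percent of the J charged, equals the Q charged divided by the J charged, 95.0%. Call this the exchange budget; at a fixed charge of J it moves in direct proportion to the Q charged. Q is the limiting reagent: its charge is less than the 30.0 mM of exchanges that the J could take.

My reckoning stops at this: Q has run out first, with conversion above 31.7% and below 95.0%. That is a range and not a split.

The forecast goes further: Q has run out first, conversion 62%, E 35%, L 21%, Z 6%, taken from “a rough consecutive-reaction estimate constrained by” that same balance.

The simulated flask gives Q has run out first, with 62.1% of the J reacted, E at 35.4%, L at 20.3% and Z at 6.30%. The first three steps ran side by side while Q lasted, with 37.9% of it present at 0.200 h, and L already read 20.1% at 0.600 h. With Q at 0%, 38% of the J stayed unreacted, and no share moved by more than 0 percentage points over the second half. The budget returns Z as (budget − E − 2 L)/3, here 6.33%. The neighbour flask with 6.0 mM of J has a budget of 158%, so its E of 31.1% and L of 34.5% give 19.3%, and that flask holds 19.4% of Z.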